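(The data were generated by integration from invented constants, noise included.)

At 4.0 h, 150 min after the last reading of Thursday's flask, I want the average chain length dp, which is E divided by chains begun.

all flasks: J 28 mM; X 84 µM
- Thursday's: Z 30 µM; the very flask that is asked about, followed so far
- Tuesday's: Z 20 µM; run made earlier
- flask: Z 30 µM; time 4.0 h

| run | time / min | E / % | J / % |
|---|---|---|---|
| Thursday's | 8.00 | 0.5 | 90.8 |
| Thursday's | 25.0 | 5.0 | 71.3 |
| Thursday's | 40.0 | 10.5 | 55.8 |
| Thursday's | 60.0 | 16.2 | 38.8 |
| Thursday's | 90.0 | 23.1 | 22.5 |
| Tuesday's | 8.00 | 1.1 | 90.8 |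
| Tuesday's | 25.0 | 5.9 | 70.5 |
| Tuesday's | 40.0 | 11.6 | 54.4 |
| Tuesday's | 60.0 | 18.4 | 37.4 |
| Tuesday's | 90.0 | 25.5 | 20.7 |

(each reading ± 0.3 percentage points)

- average number of monomer units in a chain (chains begun, living or dead) at 4.0 h
- part of the J that has reacted at 4.0 h

- the average divides the monomer in chains by the number of chains begun, living and dead together
- the numbers in the tables scatter with a standard deviation of 0.3 percentage points
- the earlier runs do not show the number of chains; that part of a forecast is a guess

The readings show no chains, so I bound them from one side. Tuesday's flask, with less Z, holds 25.5% E at its last reading against 23.1% in Thursday's flask. So I take Z as an inhibitor that removes one X each, and I let each chain need one X. Thursday's flask then begins at most X charged minus Z charged, the chain ceiling 54.0 µM, and E over this ceiling is a floor for dp.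

I take E at 4.0 h to lie between the last reading and that reading plus the J left, 45.6%. The floor therefore lies between 120 and 236. Between Thursday's last two readings, E gained 42.3% of the J lost, a reading with its scatter. Applied to the J left, it gives E near 32.6% and a floor near 169. Above the floor I have no limit on dp, for the readings show no chains.

The forecast says dp 175, from 105 to 250, and c 98.5%, with “My guess for chains begun is 84 − 30 ≈ 54 µM”. Its dp stands between the two ends of my floor, with E at 35 percent where I take 32.6%.

    J + X → Q + E (k = 0.670 L mol⁻¹ min⁻¹)
    J + Q → E + Q, rate k2*[Q]*[J] (k = 240 L mol⁻¹ min⁻¹)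
    X + E → L (k = 0.140 L mol⁻¹ min⁻¹)
    J → G (k = 0.0110 min⁻¹)
    X + Z → D (k = 7400 L mol⁻¹ min⁻¹)

The flask gives dp 248 and c 98.8%. At 4.00 h, the living end Q stands at 0.0365 mM in this flask, which is 67.6% of the ceiling, and the E of 32.4% over the ceiling gives a floor of 168, below the dp found. In the neighbour charged with 0.34 mM of X, the ceiling is 310 µM, its E of 63.2% gives a floor of 57.1, and its dp is 125.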